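**Retrosynthetic overview**
- The target comes from one hydrogenolysis of a bis-benzyl ether in which the central phenol and the side-chain CH2 are tied up as a trans-2-aryl-3-methyl-2,3-dihydrobenzofuran (an internal benzyl-type ether).
- Key step: one acid treatment of an open-chain triol closes the tetrahydrofuran and the dihydrobenzofuran together; all three benzylic centres are set under thermodynamic control, so every earlier carbinol can be an epimer mixture.
- The triol comes from an aryllithium (carrying the side-chain alcohol) added to a 3,4-cis-dimethyl-γ-lactone, followed by borohydride.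
- The lactone comes from Rh-catalysed desymmetrisation of meso-2,3-dimethylsuccinic anhydride with an arylzinc, which fixes both methyl centres of the ring.
- The side-chain centre comes from Pd α-arylation of 4'-benzyloxypropiophenone followed by a dynamic-kinetic-resolution hydrogenation.

Assumption: the catalyst antipode named in step 6 is that taken, by analogy with the parent reaction, to give the drawn configuration (the other antipode is used if the sense proves opposite); carbinol centres that are ionised in step 8 are carried as epimer mixtures.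

**Step 1**
Reactants: 1 2,3-dimethylmaleic anhydride
Product: 2 cis-2,3-dimethylsuccinic anhydride, i.e. meso (3R,4S)-3,4-dimethyloxolane-2,5-dione
Conditions: H2 (4 atm), 10% Pd/C, EtOAc, rt
Reagents that add atoms: none
Why: Heterogeneous catalytic hydrogenation adds H2 syn to the ring alkene, so only the cis (meso) anhydride forms.

**Step 2**
Reactants: 2 cis-2,3-dimethylsuccinic anhydride; 3 1-(benzyloxy)-4-bromobenzene
Product: 6 (2R,3S)-4-[4-(benzyloxy)phenyl]-2,3-dimethyl-4-oxobutanoic acid, via aryllithium 4 (not isolated), via arylzinc triflate 5 (not isolated)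
Conditions: 3, n-BuLi, THF, −78 °C; Zn(OTf)2, −78 °C → rt; then 2, [Rh(cod)Cl]2 (4 mol %), TADDOL-PNMe2 (8 mol %, one enantiomer, chosen to furnish (2R,3S)-6), DMF/THF, 50 °C; 1 M HCl
Reagents that add atoms: none
Why: Rh/phosphoramidite-catalysed enantioselective desymmetrisation of a meso anhydride (acyl cross-coupling with an arylzinc made in situ) opens one enantiotopic C(O)–O bond, so both methyl centres become fixed in absolute terms without either being touched.

**Step 3**
Reactants: 6 (2R,3S)-4-[4-(benzyloxy)phenyl]-2,3-dimethyl-4-oxobutanoic acid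
Product: 8 (3R,4S)-5-[4-(benzyloxy)phenyl]-3,4-dimethyloxolan-2-one (C5 epimers), via hydroxy acid 7 (not isolated)
Conditions: NaOH (1.0 equiv), NaBH4, MeOH/H2O, 0 °C; then 2 M HCl, rt
Reagents that add atoms: none
Why: Borohydride reduction of the aryl ketone and acid-induced γ-lactonisation; the new benzylic centre is deliberately left as an epimer mixture because it is ionised and reset in step 8, and the cold, hydroxide-free medium does not enolise the methyl centres.

**Step 4**
Reactants: 9 4-bromo-2-iodophenol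
Product: 10 4-bromo-2-iodo-1-(methoxymethoxy)benzene
Conditions: MOMCl, i-Pr2NEt, CH2Cl2, 0 °C → rt
Reagents that add atoms: chloromethyl methyl ether (MOMCl), COCCl
Why: O-alkylation of the phenoxide (Williamson-type acetal formation) gives a base-stable ether that the acid of step 8 removes during ring closure.

**Step 5**
Reactants: 10 4-bromo-2-iodo-1-(methoxymethoxy)benzene; 11 1-[4-(benzyloxy)phenyl]propan-1-one
Product: 12 rac-1-[4-(benzyloxy)phenyl]-2-[5-bromo-2-(methoxymethoxy)phenyl]propan-1-one
Conditions: Pd2(dba)3 (1 mol %), Xantphos (2.4 mol %), NaOt-Bu (1.3 equiv), THF, 60 °C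
Reagents that add atoms: none
Why: Buchwald–Hartwig-type Pd-catalysed ketone α-arylation in which oxidative addition is selective for C–I over C–Br; the new centre is racemic and configurationally labile, which step 6 exploits.

**Step 6**
Reactants: 12 rac-1-[4-(benzyloxy)phenyl]-2-[5-bromo-2-(methoxymethoxy)phenyl]propan-1-one
Product: 13 (1S,2S)-1-[4-(benzyloxy)phenyl]-2-[5-bromo-2-(methoxymethoxy)phenyl]propan-1-ol
Conditions: RuCl2[(R)-xylBINAP][(R)-DAIPEN] (1 mol %), KOt-Bu (0.2 equiv), H2 (8 atm), i-PrOH/THF, 25 °C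
Reagents that add atoms: none
Why: Noyori asymmetric hydrogenation with dynamic kinetic resolution: t-BuOK racemises the acidic α-aryl centre faster than reduction, while the catalyst sets the (S)-carbinol and consumes the Felkin-matched (S)-ketone, so C2 (the future side-chain centre) is set as S.

**Step 7**
Reactants: 13 (1S,2S)-1-[4-(benzyloxy)phenyl]-2-[5-bromo-2-(methoxymethoxy)phenyl]propan-1-ol; 8 (3R,4S)-5-[4-(benzyloxy)phenyl]-3,4-dimethyloxolan-2-one (C5 epimers)
Product: 16 (2S,3R)-1-[4-(benzyloxy)phenyl]-4-{3-[(1S,2S)-1-[4-(benzyloxy)phenyl]-1-hydroxypropan-2-yl]-4-(methoxymethoxy)phenyl}-2,3-dimethylbutane-1,4-diol (C1 and C4 epimers), via dilithio species 14 (not isolated), via hydroxy ketone 15 (not isolated)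
Conditions: 13, n-BuLi (2.05 equiv), THF, −78 °C; 8, −78 °C; then MeOH, NaBH4, −78 → 0 °C
Reagents that add atoms: none
Why: O-deprotonation and Br/Li exchange, 1,2-addition of the aryllithium to the γ-lactone (mono-addition through the lactolate) and borohydride reduction of the released aryl ketone; the two new carbinol centres are epimer mixtures that converge in step 8 and no existing centre is touched.

**Step 8 (key step)**
Reactants: 16 (2S,3R)-1-[4-(benzyloxy)phenyl]-4-{3-[(1S,2S)-1-[4-(benzyloxy)phenyl]-1-hydroxypropan-2-yl]-4-(methoxymethoxy)phenyl}-2,3-dimethylbutane-1,4-diol (C1 and C4 epimers)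
Product: 17 (2S,3S)-2-[4-(benzyloxy)phenyl]-5-{(2R,3R,4S,5S)-5-[4-(benzyloxy)phenyl]-3,4-dimethyloxolan-2-yl}-3-methyl-2,3-dihydro-1-benzofuran
Conditions: TFA (10 equiv), H2O (5 equiv), CH2Cl2 (0.01 M), −20 → 20 °C, HPLC control; NaHCO3
Reagents that add atoms: none
Why: Brønsted-acid SN1 double cycloetherification through p-alkoxybenzyl cations: the 1,4-diol closes reversibly to the tetrahydrofuran so that every carbinol epimer funnels to the most stable ring with each aryl trans to its neighbouring methyl, while the side-chain cation is captured by the ortho MOM-ether oxygen with loss of the MOM group to give the trans-dihydrobenzofuran, the three methyl-bearing centres not being involved.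

**Step 9**
Reactants: 17 (2S,3S)-2-[4-(benzyloxy)phenyl]-5-{(2R,3R,4S,5S)-5-[4-(benzyloxy)phenyl]-3,4-dimethyloxolan-2-yl}-3-methyl-2,3-dihydro-1-benzofuran
Product: 19 4-[(2R,3R,4S,5S)-5-(4-hydroxyphenyl)-3,4-dimethyloxolan-2-yl]-2-[(2R)-1-(4-hydroxyphenyl)propan-2-yl]phenol, via triphenol 18 (not isolated)
Conditions: H2 (1 atm), 10% Pd/C, EtOAc/AcOH (10:1), rt, stopped on consumption of 18
Reagents that add atoms: none
Why: Catalytic hydrogenolysis removes both O-benzyl groups and then the benzylic C–O bond of the dihydrobenzofuran (an aryl benzyl ether, as in pterocarpan-to-isoflavan openings), whereas the dialkyl benzylic ethers of the tetrahydrofuran react much more slowly; the benzofuran C3 becomes the (R) side-chain centre without change.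

**Compound list**
1 | 2,3-dimethylmaleic anhydride | CC1=C(C)C(=O)OC1=O | starting material
2 | cis-2,3-dimethylsuccinic anhydride (meso, 3R,4S) | C[C@@H]1[C@H](C)C(=O)OC1=O | intermediate
3 | 1-(benzyloxy)-4-bromobenzene | Brc1ccc(OCc2ccccc2)cc1 | starting material
4 | [4-(benzyloxy)phenyl]lithium | [Li]c1ccc(OCc2ccccc2)cc1 | intermediate
5 | [4-(benzyloxy)phenyl]zinc triflate | FC(F)(F)S(=O)(=O)O[Zn]c1ccc(OCc2ccccc2)cc1 | intermediate
6 | (2R,3S)-4-[4-(benzyloxy)phenyl]-2,3-dimethyl-4-oxobutanoic acid | C[C@@H](C(=O)O)[C@H](C)C(=O)c1ccc(OCc2ccccc2)cc1 | intermediate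
7 | (2R,3S)-4-[4-(benzyloxy)phenyl]-4-hydroxy-2,3-dimethylbutanoic acid (C4 epimers) | C[C@@H](C(=O)O)[C@H](C)C(O)c1ccc(OCc2ccccc2)cc1 | intermediate
8 | (3R,4S)-5-[4-(benzyloxy)phenyl]-3,4-dimethyloxolan-2-one (C5 epimers) | C[C@@H]1[C@H](C)C(c2ccc(OCc3ccccc3)cc2)OC1=O | intermediate
9 | 4-bromo-2-iodophenol | Oc1ccc(Br)cc1I | starting material
10 | 4-bromo-2-iodo-1-(methoxymethoxy)benzene | COCOc1ccc(Br)cc1I | intermediate
11 | 1-[4-(benzyloxy)phenyl]propan-1-one | CCC(=O)c1ccc(OCc2ccccc2)cc1 | starting material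
12 | rac-1-[4-(benzyloxy)phenyl]-2-[5-bromo-2-(methoxymethoxy)phenyl]propan-1-one | COCOc1ccc(Br)cc1C(C)C(=O)c1ccc(OCc2ccccc2)cc1 | intermediate
13 | (1S,2S)-1-[4-(benzyloxy)phenyl]-2-[5-bromo-2-(methoxymethoxy)phenyl]propan-1-ol | COCOc1ccc(Br)cc1[C@H](C)[C@H](O)c1ccc(OCc2ccccc2)cc1 | intermediate
14 | lithium (1S,2S)-1-[4-(benzyloxy)phenyl]-2-[5-lithio-2-(methoxymethoxy)phenyl]propan-1-olate | COCOc1ccc([Li])cc1[C@H](C)[C@H](O[Li])c1ccc(OCc2ccccc2)cc1 | intermediate
15 | (2R,3S)-4-[4-(benzyloxy)phenyl]-1-{3-[(1S,2S)-1-[4-(benzyloxy)phenyl]-1-hydroxypropan-2-yl]-4-(methoxymethoxy)phenyl}-4-hydroxy-2,3-dimethylbutan-1-one (C4 epimers, in equilibrium with its lactol) | C[C@@H](C(=O)c1ccc(OCOC)c([C@H](C)[C@H](O)c2ccc(OCc3ccccc3)cc2)c1)[C@H](C)C(O)c1ccc(OCc2ccccc2)cc1 | intermediate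
16 | (2S,3R)-1-[4-(benzyloxy)phenyl]-4-{3-[(1S,2S)-1-[4-(benzyloxy)phenyl]-1-hydroxypropan-2-yl]-4-(methoxymethoxy)phenyl}-2,3-dimethylbutane-1,4-diol (C1 and C4 epimers) | C[C@@H](C(O)c1ccc(OCOC)c([C@H](C)[C@H](O)c2ccc(OCc3ccccc3)cc2)c1)[C@H](C)C(O)c1ccc(OCc2ccccc2)cc1 | intermediate
17 | (2S,3S)-2-[4-(benzyloxy)phenyl]-5-{(2R,3R,4S,5S)-5-[4-(benzyloxy)phenyl]-3,4-dimethyloxolan-2-yl}-3-methyl-2,3-dihydro-1-benzofuran | C[C@@H]1[C@H](C)[C@@H](c2ccc(OCc3ccccc3)cc2)O[C@H]1c1ccc2O[C@H](c3ccc(OCc4ccccc4)cc3)[C@@H](C)c2c1 | intermediate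
18 | 4-[(2S,3S)-5-{(2R,3R,4S,5S)-5-(4-hydroxyphenyl)-3,4-dimethyloxolan-2-yl}-3-methyl-2,3-dihydro-1-benzofuran-2-yl]phenol | C[C@@H]1[C@H](C)[C@@H](c2ccc(O)cc2)O[C@H]1c1ccc2O[C@H](c3ccc(O)cc3)[C@@H](C)c2c1 | intermediate
19 | 4-[(2R,3R,4S,5S)-5-(4-hydroxyphenyl)-3,4-dimethyloxolan-2-yl]-2-[(2R)-1-(4-hydroxyphenyl)propan-2-yl]phenol | C[C@@H]1[C@H](C)[C@@H](c2ccc(O)cc2)O[C@H]1c1ccc(O)c([C@H](C)Cc2ccc(O)cc2)c1 | target

**Step count**
Total: 9 steps. Longest linear sequence: 6 steps (4 → 5 → 6 → 7 → 8 → 9, from compound 9; the branch 1 → 2 → 3 → 7 → 8 → 9 is also 6).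

**Steps most likely to fail, with fallbacks**

Step 8 (double ring closure). The risks are E1 loss of a proton next to a benzylic cation, which would scramble a methyl-bearing centre, incomplete convergence of the carbinol epimers, and by-products from the released formaldehyde. The fallback sets out from 13 (together with 8) and comes back at 17, forming the rings one after the other. Treating 13 with TFA in CH2Cl2 at −20 °C closes only the dihydrobenzofuran, by the same MOM-oxygen capture, to give (2S,3S)-2-[4-(benzyloxy)phenyl]-5-bromo-3-methyl-2,3-dihydro-1-benzofuran F1, whose ee at C3 can be checked on this small fragment. Br/Li exchange of F1 (n-BuLi, −78 °C), addition to lactone 8 and NaBH4 reduction give (2S,3R)-1-[4-(benzyloxy)phenyl]-4-{(2S,3S)-2-[4-(benzyloxy)phenyl]-3-methyl-2,3-dihydro-1-benzofuran-5-yl}-2,3-dimethylbutane-1,4-diol F2 as carbinol epimers. The tetrahydrofuran is then closed alone with BF3·OEt2 in CH2Cl2 at −40 °C, where no acetal has to be cleaved, to give 17.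

Step 6 (dynamic kinetic resolution). The risks are slow reduction of the hindered, electron-rich ketone and modest ee or dr. The fallback sets out from 12 and comes back at 13, setting the centre by reagent-controlled hydroboration instead. NaBH4 in MeOH at 0 °C gives racemic 1-[4-(benzyloxy)phenyl]-2-[5-bromo-2-(methoxymethoxy)phenyl]propan-1-ol F3 (mainly the Felkin 1S*,2S* pair). Burgess reagent (syn elimination, no acid) gives 4-bromo-2-[(E)-1-[4-(benzyloxy)phenyl]prop-1-en-2-yl]-1-(methoxymethoxy)benzene F4. Hydroboration with the appropriate antipode of monoisopinocampheylborane followed by NaOH/H2O2 adds H and B syn across the E alkene, with boron on the less substituted carbon, and returns (1S,2S)-13.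

Step 9 (selective hydrogenolysis). The risks are that the dihydrobenzofuran C–O bond resists neutral Pd/C, or that forcing conditions begin to open the tetrahydrofuran. The fallback sets out from 17 and comes back at 19. The hydrogenolysis is stopped at the triphenol 18 (Pd/C, H2, EtOAc, no acid, short time). The dihydrobenzofuran is then opened without a metal catalyst using NaBH4 in aqueous NaOH/EtOH at 70 °C: the phenoxide of the C2 4-hydroxyphenyl group expels the ring phenoxide to give a p-quinone methide, which borohydride reduces by 1,6-addition. The tetrahydrofuran, whose leaving group would be an alkoxide, should stay closed. No new compound is needed.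

**Further compounds**
F1 | step 8 | (2S,3S)-2-[4-(benzyloxy)phenyl]-5-bromo-3-methyl-2,3-dihydro-1-benzofuran | Brc1ccc2O[C@H](c3ccc(OCc4ccccc4)cc3)[C@@H](C)c2c1
F2 | step 8 | (2S,3R)-1-[4-(benzyloxy)phenyl]-4-{(2S,3S)-2-[4-(benzyloxy)phenyl]-3-methyl-2,3-dihydro-1-benzofuran-5-yl}-2,3-dimethylbutane-1,4-diol (C1 and C4 epimers) | C[C@@H](C(O)c1ccc2O[C@H](c3ccc(OCc4ccccc4)cc3)[C@@H](C)c2c1)[C@H](C)C(O)c1ccc(OCc2ccccc2)cc1
F3 | step 6 | rac-1-[4-(benzyloxy)phenyl]-2-[5-bromo-2-(methoxymethoxy)phenyl]propan-1-ol | COCOc1ccc(Br)cc1C(C)C(O)c1ccc(OCc2ccccc2)cc1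
F4 | step 6 | 4-bromo-2-[(E)-1-[4-(benzyloxy)phenyl]prop-1-en-2-yl]-1-(methoxymethoxy)benzene | COCOc1ccc(Br)cc1/C(C)=C/c1ccc(OCc2ccccc2)cc1
F0 | step 9 | none | none
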